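## Retrosynthetic overview

1. Numbering: indane C1 (aroyl), C2 (4-hydroxyphenyl), C3 (3,5-dihydroxyphenyl); ring A = C3a, C4(O), C5, C6(O), C7, C7a; C8 = exocyclic carbon on C1. The plan rests on ring A. C3a is ortho/para to O4/O6 and can be bonded to C3 by electrophilic substitution. C7a is meta to both oxygens and has to act as an aryl–metal nucleophile.
2. Key disconnection C1–C7a: C3 is held as a ketone conjugated to C2=C1, and a C7a boronate is handed to chiral rhodium and added to C1. This closes the five-membered ring, the only ring built; ring A and the three pendant arenes are bought.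
3. C8 travels as an (S)-silyloxy carbinol, so C1 is not enolisable until the end. After ring closure the C3 ketone becomes an enol triflate and takes the resorcinol ring by Negishi coupling. C2=C3 is then hydrogenated anti to the C1 side chain to give the all-cis triad; desilylation, oxidation at C8 and hydrogenolysis finish the synthesis.
4. The enone comes from three pieces: the ring A aldehyde (Vilsmeier formylation at C3a of dibenzylated 5-bromoresorcinol), a resolved aryl propargyl silyl ether (C1, C2, C8) and 4-benzyloxyiodobenzene. Hydroxyl-directed trans-hydrostannation and Stille coupling fix the E geometry; oxidation and Miyaura borylation follow.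

Key step: step 11

Remark on the target: the SMILES decodes as the all-cis (1R,2R,3R) isomer (C1 aroyl, C2 aryl and C3 aryl on one face), the less stable arrangement at C1, so C1 is kept non-enolisable up to step 16.

Remark on step 11: the sense of induction of a C2-symmetric diene on this tethered α-aryl enone cannot be read safely from α-unsubstituted chalcones; (R,R)-Ph-bod* is written as the antipode matched with (S)-C8, its mirror image is equally available, and a C1 epimer would be a separable diastereomer because C8 is enantiopure.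

## Route

Step 1
Reactants: 1 5-bromoresorcinol
Product: 2 1,3-bis(benzyloxy)-5-bromobenzene
Conditions: BnBr (2.3 equiv), K2CO3 (2.5 equiv), DMF, rt → 50 °C
Reagents that add atoms: benzyl bromide, BrCc1ccccc1
Why: Williamson ether synthesis on both phenols; benzyl is chosen because all aryl ethers can leave at the end by neutral hydrogenolysis that does not disturb the epimerisable C1.

Step 2
Reactants: 2 1,3-bis(benzyloxy)-5-bromobenzene
Product: 4 2,4-bis(benzyloxy)-6-bromobenzaldehyde, via aryl iminium chloride 3 (not isolated)
Conditions: POCl3 (2 equiv), DMF, 0 → 75 °C; then ice-water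
Reagents that add atoms: N,N-dimethylformamide, CN(C)C=O; water, O
Why: Vilsmeier–Haack formylation attacks the position para to one ether and ortho to the other (future C3a) rather than the crowded site between the two benzyloxy groups, needs no Lewis acid that would strip benzyl ethers, and places C3 next to the C7a bromide.

Step 3
Reactants: 5 4-(benzyloxy)benzaldehyde; 6 ethynylmagnesium bromide
Product: 7 rac-1-[4-(benzyloxy)phenyl]prop-2-yn-1-ol
Conditions: HC≡CMgBr (0.5 M in THF, 1.2 equiv), THF, 0 °C; aq NH4Cl
Reagents that add atoms: none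
Why: Grignard 1,2-addition to a non-enolisable aromatic aldehyde brings in C1 and C2 as the alkyne carbons and forms the C8 carbinol as the racemate.

Step 4
Reactants: 7 rac-1-[4-(benzyloxy)phenyl]prop-2-yn-1-ol
Product: 8 (S)-1-[4-(benzyloxy)phenyl]prop-2-yn-1-ol
Conditions: Novozym 435 (immobilised lipase B of Candida antarctica), vinyl acetate (3 equiv), MTBE, 35 °C, stopped just past half conversion; chromatography
Reagents that add atoms: none
Why: Lipase-catalysed kinetic resolution by irreversible transesterification, known for 1-arylprop-2-yn-1-ols, acylates the (R)-alcohol (aryl as large, ethynyl as medium group), so the unreacted (S)-alcohol should remain in very high enantiomeric purity and fixes C8.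

Step 5
Reactants: 8 (S)-1-[4-(benzyloxy)phenyl]prop-2-yn-1-ol
Product: 9 (S)-{1-[4-(benzyloxy)phenyl]prop-2-yn-1-yl}oxy(tert-butyl)dimethylsilane
Conditions: TBSCl (1.3 equiv), imidazole (2.5 equiv), DMF, rt
Reagents that add atoms: tert-butyldimethylsilyl chloride, CC(C)(C)[Si](C)(C)Cl
Why: Imidazole-promoted O-silylation does not touch the C8–O bond, so the configuration is retained, and it masks C8–OH so that only the later C3–OH can act as a directing group.

Step 6
Reactants: 9 (S)-propargyl silyl ether; 4 2,4-bis(benzyloxy)-6-bromobenzaldehyde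
Product: 11 (4R)-1-[2,4-bis(benzyloxy)-6-bromophenyl]-4-[4-(benzyloxy)phenyl]-4-(tert-butyldimethylsilyloxy)but-2-yn-1-ol as both C3 carbinol epimers, via lithium acetylide 10 (not isolated)
Conditions: 9, n-BuLi (1.0 equiv), THF, −78 °C; then 4, −78 → −20 °C; aq NH4Cl
Reagents that add atoms: none
Why: Acetylide 1,2-addition forms C2–C3 without bromine–lithium exchange at C7a; the new C3 carbinol forms unselectively, which is harmless because it is oxidised in step 9, and C8 is spatially unchanged (its descriptor reads R only because the internal alkynyl group now outranks aryl).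

Step 7
Reactants: 11 C3-epimeric propargylic alcohol
Product: 12 (2Z,4S)-1-[2,4-bis(benzyloxy)-6-bromophenyl]-4-[4-(benzyloxy)phenyl]-4-(tert-butyldimethylsilyloxy)-2-(tributylstannyl)but-2-en-1-ol (C3 epimers; tin on C2, cis to C8)
Conditions: [Cp*RuCl]4 (2.5 mol %), Bu3SnH (1.1 equiv, slow addition), CH2Cl2, rt
Reagents that add atoms: tributyltin hydride, CCCC[SnH](CCCC)CCCC
Why: Ruthenium-catalysed hydroxyl-directed trans-hydrostannation uses a hydrogen bond from the free C3–OH to the chloride on ruthenium to steer tin to the proximal C2 while hydrogen arrives anti at C1, so C8 ends trans to C3, and the silyl ether at C8 cannot compete as a director.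

Step 8
Reactants: 12 (Z)-alkenylstannane; 13 1-(benzyloxy)-4-iodobenzene
Product: 14 (2E,4S)-1-[2,4-bis(benzyloxy)-6-bromophenyl]-2,4-bis[4-(benzyloxy)phenyl]-4-(tert-butyldimethylsilyloxy)but-2-en-1-ol (C3 epimers)
Conditions: 13 (1.3 equiv), Pd(PPh3)4 (10 mol %), Cu(O2CC4H3S) (copper thiophene-2-carboxylate, 1.5 equiv), [Bu4N][Ph2PO2] (1.5 equiv), DMF, rt
Reagents that add atoms: none
Why: Copper-assisted Stille–Migita coupling proceeds with retention at C2, so the new aryl group ends cis to C8; the aryl iodide adds to zerovalent palladium at room temperature where the hindered electron-rich C7a–Br bond does not, and the phosphinate traps tin without fluoride, which spares the silyl ether.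

Step 9
Reactants: 14 (E)-allylic alcohol
Product: 15 (2E,4S)-1-[2,4-bis(benzyloxy)-6-bromophenyl]-2,4-bis[4-(benzyloxy)phenyl]-4-(tert-butyldimethylsilyloxy)but-2-en-1-one
Conditions: Dess–Martin periodinane (1.3 equiv), NaHCO3, CH2Cl2, 0 °C → rt, light excluded
Reagents that add atoms: none
Why: Buffered Dess–Martin oxidation of the crowded, acid-sensitive benzylic and allylic C3 carbinol merges both epimers into one E-enone without ionising the alcohol.

Step 10
Reactants: 15 bromo enone; 16 bis(pinacolato)diboron
Product: 17 (2E,4S)-1-[2,4-bis(benzyloxy)-6-(4,4,5,5-tetramethyl-1,3,2-dioxaborolan-2-yl)phenyl]-2,4-bis[4-(benzyloxy)phenyl]-4-(tert-butyldimethylsilyloxy)but-2-en-1-one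
Conditions: 16 (1.5 equiv), PdCl2(dppf) (5 mol %), KOAc (3 equiv), dioxane, 80 °C
Reagents that add atoms: none
Why: Miyaura borylation (oxidative addition at C7a–Br, acetate-assisted transmetalation, reductive elimination) installs boron at C7a; KOAc is too weak to start Suzuki coupling or to deprotonate C8–H, and the crowded trisubstituted enone is a poor partner for competing carbopalladation at this temperature.

Step 11
Reactants: 17 boryl enone
Product: 18 (2S,3R)-5,7-bis(benzyloxy)-2-[4-(benzyloxy)phenyl]-3-{(S)-[4-(benzyloxy)phenyl](tert-butyldimethylsilyloxy)methyl}indan-1-one (2,3-trans; indanone C3 is target C1, indanone C1 is target C3)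
Conditions: [RhCl(C2H4)2]2 (2.5 mol %), (R,R)-Ph-bod* [(1R,4R)-2,5-diphenylbicyclo[2.2.2]octa-2,5-diene, 5.5 mol %], KOH (0.2 equiv), dioxane/H2O 10:1, 50 °C
Reagents that add atoms: none
Why: Hydroxide turns the chloride precatalyst into a diene–Rh–OH complex of monovalent rhodium, the C7a–B bond transmetalates to it, and the C7a–Rh aryl binds the tethered C1=C2 alkene and inserts it syn, which forms C1–C7a and leaves rhodium on C2 as an oxa-π-allyl enolate that water protonates with return of Rh–OH. The closest known reaction type is the rhodium-catalysed asymmetric intramolecular 1,4-addition (Hayashi–Miyaura type) of 2'-(pinacolboryl)chalcones to 3-substituted indan-1-ones, and here the enone only carries an extra α-aryl group and a β-alkyl in place of a β-aryl group. The one ring closed is C1–C2–C3–C3a–C7a, formally a 5-endo-trig closure, which is feasible because the bond forms by inner-sphere migratory insertion from a metal already π-bound to the alkene and not by attack of a free nucleophile. C1 is set by the alkene face that the chiral diene lets rhodium bind, and the substrate pushes the same way: the C2 aryl group cis to C8 forces C8–H into the alkene plane (allylic 1,3-strain), so OTBS and aryl flank opposite faces and the aryl–rhodium adds anti to the C8–O bond (Felkin–Anh type), which for (S)-C8 gives (R)-C1, whereas the opposite C8 configuration would put the silyloxy group on the face C7a must attack. C2 is set by protonation of the enolate, stays exchangeable in the basic medium and should settle trans to the C1 side chain; it is erased in step 12 in any case. The step needs insertion to outrun protodeboronation and needs C8–H to stay in place, which is secured by the tether, the highly active diene–rhodium aryl, the small amount of base, and the in-plane C8–H bond that is orthogonal to the enone π-system and therefore poorly acidic.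

Step 12
Reactants: 18 trans-indanone
Product: 20 (1S)-4,6-bis(benzyloxy)-2-[4-(benzyloxy)phenyl]-1-{(S)-[4-(benzyloxy)phenyl](tert-butyldimethylsilyloxy)methyl}-1H-inden-3-yl trifluoromethanesulfonate, via potassium enolate 19 (not isolated)
Conditions: KN(SiMe3)2 (0.98 equiv), THF, −78 °C; N-(5-chloropyridin-2-yl)bis(trifluoromethanesulfonimide) (1.1 equiv), −78 → 0 °C; aq NH4Cl
Reagents that add atoms: N-(5-chloropyridin-2-yl)bis(trifluoromethanesulfonimide), FC(F)(F)S(=O)(=O)N(c1ccc(Cl)cn1)S(=O)(=O)C(F)(F)F
Why: Enol triflate formation by deprotonation at C2, the only enolisable position, and O-sulfonylation turns the C3 ketone into a C2=C3 alkenyl electrophile; slightly less than one equivalent of base leaves no strong base to remove the now indenylic C1–H, so C1 is spatially retained (descriptor S only by a priority change).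

Step 13
Reactants: 20 indenyl triflate; 2 1,3-bis(benzyloxy)-5-bromobenzene
Product: 23 (1S)-4,6-bis(benzyloxy)-3-[3,5-bis(benzyloxy)phenyl]-2-[4-(benzyloxy)phenyl]-1-{(S)-[4-(benzyloxy)phenyl](tert-butyldimethylsilyloxy)methyl}-1H-indene, via aryllithium 21 (not isolated), via arylzinc chloride 22 (not isolated)
Conditions: 2 (1.6 equiv), n-BuLi (1.5 equiv), THF, −78 °C; ZnCl2 (1.6 equiv), −78 °C → rt; then 20, Pd(OAc)2 (5 mol %), SPhos (10 mol %), THF, 50 °C
Reagents that add atoms: none
Why: Negishi cross-coupling with a bulky biarylphosphine builds the hindered C3–aryl bond next to the C4 ether without any added base, so the acidic C1–H of the indene is not exchanged and C1 is kept.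

Step 14
Reactants: 23 tetrasubstituted indene
Product: 24 (1R,2R,3R)-4,6-bis(benzyloxy)-3-[3,5-bis(benzyloxy)phenyl]-2-[4-(benzyloxy)phenyl]-1-{(S)-[4-(benzyloxy)phenyl](tert-butyldimethylsilyloxy)methyl}indane (all-cis)
Conditions: [Ir(cod)(PCy3)(py)][B(C6H3-3,5-(CF3)2)4] (5–10 mol %), H2 (50–100 bar), CH2Cl2, rt
Reagents that add atoms: none
Why: Homogeneous iridium-catalysed hydrogenation of an unfunctionalised tetrasubstituted alkene, a reaction type known for 2,3-disubstituted indenes, delivers both hydrogens syn from the face opposite the bulky non-coordinating C1 side chain, which pushes the C2 and C3 aryl groups onto the side-chain face and sets (2R,3R), while benzyl ethers are not cleaved by this catalyst.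

Step 15
Reactants: 24 all-cis silyl ether
Product: 25 (S)-[4-(benzyloxy)phenyl]{(1R,2R,3R)-4,6-bis(benzyloxy)-3-[3,5-bis(benzyloxy)phenyl]-2-[4-(benzyloxy)phenyl]indan-1-yl}methanol
Conditions: Bu4NF (1 M in THF, 3 equiv), THF, rt → 40 °C
Reagents that add atoms: none
Why: Fluoride-mediated Si–O cleavage, driven by the Si–F bond, frees C8–OH at a stage where no acidic C–H or base-labile group is present, so C1–C3 are untouched.

Step 16
Reactants: 25 C8 carbinol
Product: 26 [4-(benzyloxy)phenyl]{(1R,2R,3R)-4,6-bis(benzyloxy)-3-[3,5-bis(benzyloxy)phenyl]-2-[4-(benzyloxy)phenyl]indan-1-yl}methanone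
Conditions: Dess–Martin periodinane (1.5 equiv), NaHCO3, CH2Cl2, 0 °C; short neutral work-up
Reagents that add atoms: none
Why: Dess–Martin oxidation works by ligand exchange at iodine and removal of C8–H in a buffered medium that is neither basic nor strongly acidic, so the newly acidified C1–H should not exchange and the sacrificial C8 stereocentre is erased.

Step 17
Reactants: 26 hexabenzyl ketone
Product: 27 target, (1R,2R,3R)-all-cis
Conditions: H2 (1 atm), 10% Pd/C, EtOAc/MeOH 1:1, rt, stopped when the last benzyl ether is gone
Reagents that add atoms: none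
Why: Catalytic hydrogenolysis removes the six aryl benzyl ethers under neutral conditions that do not enolise C1, and the hindered aryl ketone becomes a poorly reducible 4-hydroxyphenyl ketone as soon as its own ether is cleaved.

## Compound list

1 | 5-bromoresorcinol | Oc1cc(O)cc(Br)c1 | starting material
2 | 1,3-bis(benzyloxy)-5-bromobenzene | Brc1cc(OCc2ccccc2)cc(OCc2ccccc2)c1 | intermediate
3 | aryl iminium chloride (Vilsmeier adduct) | C[N+](C)=Cc1c(Br)cc(OCc2ccccc2)cc1OCc1ccccc1.[Cl-] | intermediate
4 | 2,4-bis(benzyloxy)-6-bromobenzaldehyde | O=Cc1c(Br)cc(OCc2ccccc2)cc1OCc1ccccc1 | intermediate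
5 | 4-(benzyloxy)benzaldehyde | O=Cc1ccc(OCc2ccccc2)cc1 | starting material
6 | ethynylmagnesium bromide | C#C[Mg]Br | starting material
7 | rac-1-[4-(benzyloxy)phenyl]prop-2-yn-1-ol | C#CC(O)c1ccc(OCc2ccccc2)cc1 | intermediate
8 | (S)-1-[4-(benzyloxy)phenyl]prop-2-yn-1-ol | O[C@H](c1ccc(OCc2ccccc2)cc1)C#C | intermediate
9 | (S)-propargyl TBS ether | CC(C)(C)[Si](C)(C)O[C@H](c1ccc(OCc2ccccc2)cc1)C#C | intermediate
10 | lithium acetylide of 9 | CC(C)(C)[Si](C)(C)O[C@H](c1ccc(OCc2ccccc2)cc1)C#C[Li] | intermediate
11 | propargylic alcohol, C3 epimers, C8 fixed | CC(C)(C)[Si](C)(C)O[C@H](c1ccc(OCc2ccccc2)cc1)C#CC(O)c1c(Br)cc(OCc2ccccc2)cc1OCc1ccccc1 | intermediate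
12 | (2Z,4S)-alkenylstannane, C3 epimers | CC(C)(C)[Si](C)(C)O[C@H](c1ccc(OCc2ccccc2)cc1)/C=C(/C(O)c1c(Br)cc(OCc2ccccc2)cc1OCc1ccccc1)[Sn](CCCC)(CCCC)CCCC | intermediate
13 | 1-(benzyloxy)-4-iodobenzene | Ic1ccc(OCc2ccccc2)cc1 | starting material
14 | (2E,4S)-allylic alcohol, C3 epimers | CC(C)(C)[Si](C)(C)O[C@H](c1ccc(OCc2ccccc2)cc1)/C=C(/C(O)c1c(Br)cc(OCc2ccccc2)cc1OCc1ccccc1)c1ccc(OCc2ccccc2)cc1 | intermediate
15 | (2E,4S)-bromo enone | CC(C)(C)[Si](C)(C)O[C@H](c1ccc(OCc2ccccc2)cc1)/C=C(/C(=O)c1c(Br)cc(OCc2ccccc2)cc1OCc1ccccc1)c1ccc(OCc2ccccc2)cc1 | intermediate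
16 | bis(pinacolato)diboron | CC1(C)OB(OC1(C)C)B1OC(C)(C)C(C)(C)O1 | starting material
17 | (2E,4S)-boryl enone (key-step precursor) | CC(C)(C)[Si](C)(C)O[C@H](c1ccc(OCc2ccccc2)cc1)/C=C(/C(=O)c1c(OCc2ccccc2)cc(OCc2ccccc2)cc1B1OC(C)(C)C(C)(C)O1)c1ccc(OCc2ccccc2)cc1 | intermediate
18 | (2S,3R)-trans-indan-1-one with (S)-C8 (key-step product) | CC(C)(C)[Si](C)(C)O[C@H](c1ccc(OCc2ccccc2)cc1)[C@H]1c2cc(OCc3ccccc3)cc(OCc3ccccc3)c2C(=O)[C@@H]1c1ccc(OCc2ccccc2)cc1 | intermediate
19 | potassium enolate of 18 | CC(C)(C)[Si](C)(C)O[C@H](c1ccc(OCc2ccccc2)cc1)[C@H]1c2cc(OCc3ccccc3)cc(OCc3ccccc3)c2C([O-])=C1c1ccc(OCc2ccccc2)cc1.[K+] | intermediate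
20 | (1S)-1H-inden-3-yl triflate | CC(C)(C)[Si](C)(C)O[C@H](c1ccc(OCc2ccccc2)cc1)[C@H]1c2cc(OCc3ccccc3)cc(OCc3ccccc3)c2C(OS(=O)(=O)C(F)(F)F)=C1c1ccc(OCc2ccccc2)cc1 | intermediate
21 | 3,5-bis(benzyloxy)phenyllithium | [Li]c1cc(OCc2ccccc2)cc(OCc2ccccc2)c1 | intermediate
22 | 3,5-bis(benzyloxy)phenylzinc chloride | Cl[Zn]c1cc(OCc2ccccc2)cc(OCc2ccccc2)c1 | intermediate
23 | (1S)-2,3-diaryl-1H-indene | CC(C)(C)[Si](C)(C)O[C@H](c1ccc(OCc2ccccc2)cc1)[C@H]1c2cc(OCc3ccccc3)cc(OCc3ccccc3)c2C(c2cc(OCc3ccccc3)cc(OCc3ccccc3)c2)=C1c1ccc(OCc2ccccc2)cc1 | intermediate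
24 | (1R,2R,3R)-all-cis indane silyl ether | CC(C)(C)[Si](C)(C)O[C@H](c1ccc(OCc2ccccc2)cc1)[C@H]1c2cc(OCc3ccccc3)cc(OCc3ccccc3)c2[C@@H](c2cc(OCc3ccccc3)cc(OCc3ccccc3)c2)[C@H]1c1ccc(OCc2ccccc2)cc1 | intermediate
25 | (1R,2R,3R)-all-cis indane, (S)-C8 carbinol | O[C@H](c1ccc(OCc2ccccc2)cc1)[C@H]1c2cc(OCc3ccccc3)cc(OCc3ccccc3)c2[C@@H](c2cc(OCc3ccccc3)cc(OCc3ccccc3)c2)[C@H]1c1ccc(OCc2ccccc2)cc1 | intermediate
26 | hexa-O-benzyl derivative of the target | O=C(c1ccc(OCc2ccccc2)cc1)[C@H]1c2cc(OCc3ccccc3)cc(OCc3ccccc3)c2[C@@H](c2cc(OCc3ccccc3)cc(OCc3ccccc3)c2)[C@H]1c1ccc(OCc2ccccc2)cc1 | intermediate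
27 | target | O=C(c1ccc(O)cc1)[C@H]1c2cc(O)cc(O)c2[C@@H](c2cc(O)cc(O)c2)[C@H]1c1ccc(O)cc1 | target

## Step count and risks

Total step count: 17. Longest linear sequence: 15 steps (steps 3–17, from 4-(benzyloxy)benzaldehyde).

**Step 11.** The aryl–rhodium may be protonated (protodeboronation) faster than it inserts into the crowded α-aryl trisubstituted enone. Alternatively, catalyst and substrate may fail to agree on the alkene face, which would give poor facial selectivity at C1. The fallback changes both metal and handle to an asymmetric reductive Heck cyclisation. It sets out from bromo enone 15, so step 10 is skipped, and comes back at indanone 18. With Pd(OAc)2, a chiral MeO-BIPHEP-type bisphosphine and HCO2H/iPr2NEt in DMF at 80–100 °C, zerovalent palladium inserts into C7a–Br and the aryl–palladium carbopalladates C1=C2. The resulting enolate of divalent palladium is released reductively by formate. This is the known cyclisation of 2'-halochalcones to 3-substituted indanones, and it forms the same C1–C7a bond under the same C8 bias. No new compound appears.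

**Step 14.** The tetrasubstituted stilbene-type alkene, flanked by the C4 ether and the C1 side chain, may not bind to iridium at all. The Brønsted acidity of iridium hydrides may ionise the electron-rich benzylic silyl ether. Slow reduction may also allow double-bond migration that erodes C1. The fallback sets out from indene 23 and uses heterogeneous hydrogenation over Pd(OH)2/C (H2, EtOAc/EtOH), the established way to reduce 2,3-diarylindenes from the open face. The loss of all benzyl groups is accepted, which gives the all-cis hexaphenol silyl ether F1. Re-benzylation of F1 with BnBr and K2CO3 in DMF at room temperature comes back to the route at 24.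

**Step 17.** During the long exposure needed to cleave six ethers, the strained all-cis ketone may epimerise at C1 on the catalyst support or in the protic solvent. The aryl ketone may also be over-reduced. The fallback inverts the last two operations, so the enolisable ketone exists only in the final flask. It sets out from carbinol 25, which is hydrogenolysed (H2, Pd/C, EtOAc/MeOH) to the all-cis heptaol F2. F2 is then treated with one equivalent of DDQ in dioxane at room temperature, the known selective dehydrogenation of 4-hydroxybenzylic alcohols to 4-hydroxyphenyl ketones. This comes back to the route at target 27.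

## Further compounds

F0 | step 11 | none | none
F1 | step 14 | (1R,2R,3R)-all-cis hexaphenol with (S)-C8 tert-butyldimethylsilyl ether | CC(C)(C)[Si](C)(C)O[C@H](c1ccc(O)cc1)[C@H]1c2cc(O)cc(O)c2[C@@H](c2cc(O)cc(O)c2)[C@H]1c1ccc(O)cc1
F2 | step 17 | (1R,2R,3R)-all-cis heptaol with (S)-C8 carbinol | O[C@H](c1ccc(O)cc1)[C@H]1c2cc(O)cc(O)c2[C@@H](c2cc(O)cc(O)c2)[C@H]1c1ccc(O)cc1
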